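The pitfall is to trust a share built on a small reading: the share of target in target plus over-reaction product (the selectivity) hangs on c(over-reaction product), often a few points against a scatter of 0.5 percentage points.

| flask | substrate | coupling partner | remark | time |
|---|---|---|---|---|
| south-west | 22 mM | 22 mM | run made earlier |  |
| north-east | 22 mM | 11 mM | run made earlier |  |
| south-east | 22 mM | 16 mM | run made earlier |  |
| south | 11 mM | 22 mM | run made earlier |  |
| green | 22 mM | 22.0 mM (fed, over 80 s) | all else is in the flask from the start; the feed brings no volume worth counting | 12 min |
| ochre | 22 mM | 22.0 mM | everything together at the start | 12 min |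
| violet | 22 mM (fed, over 5.0 min) | 22.0 mM | all else is in the flask from the start; the feed brings no volume worth counting | 12 min |
| amber | 22 mM | 22.0 mM (fed, over 5.0 min) | all else is in the flask from the start; the feed brings no volume worth counting | 12 min |

| run | time / min | target / % | over-reaction product / % | substrate / % |
|---|---|---|---|---|
| south-west | 1.33 | 12.1 | 0.7 | 87.9 |
| south-west | 3.00 | 19.8 | 3.7 | 77.0 |
| south-west | 4.00 | 23.1 | 3.8 | 72.9 |
| south-west | 6.00 | 27.5 | 5.4 | 67.1 |
| south-west | 8.00 | 29.7 | 5.6 | 64.3 |
| north-east | 0.667 | 4.9 | 0.8 | 94.8 |
| north-east | 2.00 | 11.7 | 0.4 | 87.6 |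
| north-east | 3.00 | 14.9 | 1.0 | 83.4 |
| north-east | 5.00 | 20.2 | 1.0 | 78.0 |
| north-east | 8.00 | 23.0 | 1.2 | 75.7 |
| south-east | 0.667 | 5.3 | 0.7 | 95.4 |
| south-east | 2.00 | 14.2 | 0.4 | 85.1 |
| south-east | 3.00 | 17.8 | 1.1 | 79.1 |
| south-east | 5.00 | 23.5 | 3.4 | 73.7 |
| south-east | 8.00 | 26.6 | 3.3 | 69.4 |
| south | 0.667 | 5.5 | 0.1 | 95.2 |
| south | 2.00 | 11.7 | 0.9 | 87.4 |
| south | 3.00 | 15.6 | 3.1 | 81.1 |
| south | 5.00 | 19.9 | 5.4 | 74.1 |
| south | 8.00 | 24.7 | 6.5 | 69.0 |

(each reading ± 0.5 percentage points)

- the best flask by share of target in target plus over-reaction product; "all alike" if 1.5 percentage points covers them all (green / ochre / violet / amber / all alike)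
- share of target in target plus over-reaction product at the end, green
- share of target in target plus over-reaction product at the end, ochre
- share of target in target plus over-reaction product at the end, violet
- share of target in target plus over-reaction product at the end, amber

- candidate steps: substrate + coupling partner -> target; coupling partner -> decomposed reagent; coupling partner + target -> over-reaction product

1. Take the ratio r = c(over-reaction product)/c(target) in the last reading of a run, and n, the slope of ln r against ln of the partner charge, with substrate held at 22 mM from the start.

2. Test each reading before using it. In south-west, the share is 84.1%. A scatter step up on target, with the sum moving along, raises it by 0.22 points, but the same step up on over-reaction product lowers it by 1.2 points.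

3. For n, the south-west over-reaction reading shifted by 0.5 points gives 1.98, but the north-east one gives 1.35 to 2.63. So the north-east reading is the one to know well.

4. South-west gives r = 0.189, and the partner order n 1.85. For south-east this predicts a share of 90.5%, against a reading of 89.0%. My reckoning for ochre, with south-west's charges, is 84.1%. Any share converts to an equivalent all-at-once partner charge, c_eq.

5. The forecast says violet is best: green 85%, ochre 83.5%, violet 89%, amber 87%, adding that “the violet-versus-amber ordering is uncertain”. Its amber means c_eq = 19.4 mM.

6. Violet leads at 90.3%; ochre gives 83.7%, green 83.0%, and amber 81.9% against the forecast's 87%.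

    substrate + coupling partner → target, rate k1*[substrate]^1.5*[coupling partner]^0.5 (k = 5.37 /M/min)
    coupling partner → decomposed reagent (k = 0.210 /min)
    coupling partner + target → over-reaction product (k = 7.36 /M/min)

7. Amber stood at 87.9% at 5.00 min, with 44.0% of its coupling partner present. Its end share means c_eq = 24.0 mM, more than the 22.0 mM it received. Scaling amber's ratio by n to 88 mM of coupling partner gives a share of 25.7%, and that neighbour flask stands at 35.2%.

The earlier runs and the new flask are simulated with constants of no real substance; the scatter is artificial.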